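**One step.** Picture a one-step world whose rate follows the catalyst charged: delta holds 4.00 times the catalyst of gamma, but its readings show 6.83 times the loss of left-handed substrate by 2.50 min.

| flask | left-handed substrate | right-handed substrate | solid reagent | free catalyst | impurity | remark | time |
|---|---|---|---|---|---|---|---|
| gamma | 0.060 M | 0.060 M | 1 equiv | 1.9 mol% | 0.60 mM | run made earlier |  |
| delta | 0.24 M | 0.24 M | 1 equiv | 1.9 mol% | 0.60 mM | run made earlier |  |
| flask | 0.12 M | 0.12 M | 1.00 equiv | 1.9 mol% | 0.60 mM |  | 4.0 min |

| run | time / min | right-handed substrate / % | left-handed substrate / % |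
|---|---|---|---|
| gamma | 0.667 | 49.9 | 49.7 |
| gamma | 1.33 | 49.7 | 49.5 |
| gamma | 2.00 | 49.0 | 48.1 |
| gamma | 2.50 | 49.5 | 47.6 |
| delta | 0.667 | 48.9 | 48.9 |
| delta | 1.33 | 49.8 | 48.2 |
| delta | 2.00 | 48.8 | 47.3 |
| delta | 2.50 | 49.3 | 45.9 |

(readings scatter by 0.3 percentage points)

* whether the excess of right-handed substrate over left-handed substrate among what is left of the two reaches 95 % by 4.0 min (no / yes)
* the highest excess of right-handed substrate over left-handed substrate among what is left of the two up to 4.0 min

- free catalyst is single-handed; left-handed substrate and right-handed substrate are mirror images of each other, charged as a racemate, each of them at the stated concentration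
- given per volume of solution although it is solid: solid reagent
- at the start none of the solid reagent is in solution

**Working catalyst.** Read the impurity as a catalyst poison. This flask then holds 1.68 mM of working catalyst, the catalyst charged less the impurity taken one for one; gamma holds 0.540 mM and delta 3.96 mM. Left-handed substrate lost per minute per working catalyst reads 2.13 min⁻¹ in gamma and 1.99 min⁻¹ in delta, close given a scatter of 0.3 percentage points.

**Bench note.** This flask holds the racemate, undissolved solid reagent, and catalyst of which the impurity takes a quarter. By 4.0 min, this note reckons, it has lost 13.8 mM of left-handed substrate. Right-handed loss is taken as 0.171 of that, from the last pair of scattered readings in delta, so this note reckons the excess at 5.13 %. Written as a power of ten, the ratio of right-handed to left-handed substrate has the exponent 0.0446, against 1.59 for 95 %. Leave the catalyst and impurity charges alone: in this reckoning the rate goes with the catalyst charged less the smaller impurity charge.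

**The forecast.** The forecast stands slightly higher: no, with a top of 5.5 %, “still rising at 4 min”.

**Result.** The flask gives no, with a top excess of 5.49 %.

    free catalyst + left-handed substrate ⇌ catalyst intermediate A (K = 14.0 M⁻¹, k = 34.0 M⁻¹ s⁻¹)
    free catalyst + right-handed substrate ⇌ catalyst intermediate B (K = 11.0 M⁻¹, k = 370 M⁻¹ s⁻¹)
    coupling partner + catalyst intermediate A → free catalyst + left-handed product (k = 6.70 M⁻¹ s⁻¹)
    coupling partner + catalyst intermediate B → free catalyst + right-handed product (k = 2.30 M⁻¹ s⁻¹)
    solid reagent ⇌ coupling partner, rate k5*(cs5 - [coupling partner]) while solid is left; crystals form when [coupling partner] > cs5 (solubility = 50.0 mM, k = 0.00590 s⁻¹)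
    free catalyst + impurity → spent catalyst (k = 6000 M⁻¹ s⁻¹)
    2 coupling partner → self-condensation product (k = 0.0310 M⁻¹ s⁻¹)

At 4.00 min spent catalyst stands at 26.3 % of the catalyst charged, leaving 1.68 mM in the other forms, beside the 1.68 mM of working catalyst. In the neighbour with 0.47 mol% of free catalyst, working catalyst comes to −0.0360 mM, below zero, an overhang of 6.00 % of the impurity charge. There 6.0 % of the impurity stays unbound, and the top excess is 0.0183 %.

(The runs are simulated on assumed constants, and the scatter is random.)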